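**Retrosynthetic overview**
1. The side-chain γ-lactone is formed last, by oxidative lactonisation of a 1,4-diol. The 1,2-dioxane is closed before it, by 6-exo alkylation of a tertiary C4' hydroperoxide on the allylic C1' chloride; the hydroperoxide comes from Shi epoxidation of an (E)-alkene followed by H2O2 opening at C4'.
2. The C13–C1' bond comes from a Nozaki–Hiyama–Kishi coupling of the C13 enol triflate with an (E)-C6 aldehyde made from but-3-yn-1-ol (carboalumination, ethylene oxide); C1' is then set by CBS reduction.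
3. The C6–O bond comes from a carboxyl-directed γ-C–H lactonisation. The strategy rests on the equatorial C18 carboxyl on C4 (ring A) lying peri to the equatorial 6α-hydrogen of ring B in the trans-decalin, so a temporary 18,6α-γ-lactone can be closed and later opened to the 6α-hydroxy methyl ester.
4. Rings A and B, with C4, C5, C9 and C10, come unchanged from abietic acid. Ring C is cut at C13=C14: C11–C13 become the chain, old C14 becomes the C8 methyl (8α-OH by Mukaiyama hydration), and C13 becomes an ester by Baeyer–Villiger oxidation.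
5. Ring order: A/B from the chiral pool; temporary 18,6-lactone (step 5, opened in step 6); 1,2-dioxane (step 20); side-chain γ-lactone (step 22).

Key step: step 5

Assumption (chemistry): the stereodescriptors of the target are taken literally; they place H-3' and the 4'-methyl on opposite faces, so the 1,2-dioxane/γ-lactone junction is trans (1'R,3'S,4'R), and the endgame is built for this trans fusion (a hydroperoxide conjugate addition to a butenolide would give only the cis fusion).

Locants: labdane numbering for the decalin (C17 = methyl on C8, the former C14 of abietic acid; C18 = carboxyl on C4; C19 and C20 = methyls on C4 and C10); C11–C13 for the chain on C9; C1'–C6' for the six-carbon peroxylactone unit, starting at the carbon bound to C13 (C6' = lactone carbonyl).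

**Route**

Step 1
Reactants: 1 abietic acid
Product: 3 13,14-seco keto enal acid, via 13α,14α-diol 2 (not isolated)
Conditions: OsO4 (cat.), NaIO4, 2,6-lutidine, dioxane–H2O, rt
Reagents that add atoms: osmium tetroxide, O=[Os](=O)(=O)=O (catalytic oxygen carrier); sodium periodate, [Na+].[O-]I(=O)(=O)=O
Why: Lemieux–Johnson oxidation, in which osmylation is expected at the more accessible ring C C13=C14 bond of the diene and periodate cleaves the diol, after which the remaining C7=C8 bond is part of an electron-poor enal and should resist further attack.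

Step 2
Reactants: 3 13,14-seco keto enal acid
Product: 6 8(17)-exocyclic alkene keto acid, via C17 tosylhydrazone 4 (not isolated), via allylic diazene 5 (not isolated)
Conditions: TsNHNH2 (1.05 equiv), THF, rt; catecholborane (2.5 equiv), CHCl3, 0 °C; NaOAc·3H2O, reflux
Reagents that add atoms: none
Why: Caglioti-type reductive 1,3-transposition, in which the hydrazone should form at the aldehyde rather than the hindered isopropyl ketone, and hydride reduction, sulfinate loss and retro-ene loss of N2 from the allylic diazene move the double bond to the exocyclic C8=C17 position while the hindered carboxylic acid is only borylated reversibly.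

Step 3
Reactants: 6 8(17)-exocyclic alkene keto acid
Product: 7 8α-hydroxy 13-keto acid
Conditions: Co(acac)2 (cat.), PhSiH3, O2 (1 atm), THF, rt
Reagents that add atoms: dioxygen, O=O
Why: Mukaiyama hydration, in which hydrogen-atom transfer from a cobalt hydride to the CH2 terminus gives the tertiary C8 radical, and O2 should be captured on the α face because the β face is screened by the axial C10 methyl, setting 8α-OH and 8β-CH3.

Step 4
Reactants: 7 8α-hydroxy 13-keto acid
Product: 8 8α-hydroxy 18-acid with isopropyl C13 ester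
Conditions: CF3CO3H (from urea·H2O2 and (CF3CO)2O), Na2HPO4, CH2Cl2, 0 °C to rt
Reagents that add atoms: trifluoroperacetic acid, OOC(=O)C(F)(F)F (generated from urea–hydrogen peroxide, NC(N)=O.OO, and trifluoroacetic anhydride)
Why: Baeyer–Villiger oxidation, in which the secondary isopropyl group migrates in preference to the primary C12 methylene to give the isopropyl ester, and the phosphate buffer suppresses acid-induced dehydration of the δ-hydroxy ketone to a cyclic enol ether.

Step 5
Reactants: 8 8α-hydroxy 18-acid with isopropyl C13 ester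
Product: 9 18,6α-lactone
Conditions: Mn(CF3SO3)2 (2 mol %), C2-symmetric N,N'-bis(2-pyridylmethyl)-2,2'-bipyrrolidine (2 mol %, the enantiomer that is matched to acid 8), H2O2 (aq., slow addition), (CF3)2CHOH, 0 °C
Reagents that add atoms: none
Why: The carboxylic acid binds to manganese and heterolysis of the bound peroxide, assisted by the fluorinated alcohol, should give a manganese oxo carboxylate (formally pentavalent manganese) that abstracts the equatorial 6α-hydrogen through a seven-membered transition state, after which the C6 radical is captured by the bound carboxylate oxygen (carboxylate rebound) to form the C6–O bond. The closest known reaction type is the carboxylic-acid-directed γ-C–H lactonisation of aliphatic acids with manganese aminopyridine catalysts and H2O2. The γ-lactone ring (C18, O, C6, C5, C4) closes by capture of the C6 radical by the tethered carboxylate, bridging the two equatorial peri positions C4 and C6 of the trans-decalin. The only new stereocentre, C6, is fixed by the tether, since the carboxyl sits on the α face at C4 and can deliver oxygen only to the α face of C6. The step needs site selectivity: of the γ positions, C10 has no hydrogen and the C2 hydrogens cannot be reached from an equatorial carboxyl, while the tertiary C5–H and C9–H bonds and the ester methine are sterically shielded or electronically deactivated. The fluorinated alcohol should also protect the tertiary C8 alcohol by hydrogen bonding, and the reaction is self-limiting because the directing acid is consumed.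

Step 6
Reactants: 9 18,6α-lactone
Product: 11 6α,8α-dihydroxy dimethyl ester, via dipotassium dicarboxylate 10 (not isolated)
Conditions: KOH, MeOH–H2O, 65 °C; CO2 to pH 8–9, evaporate; MeI, DMF, rt
Reagents that add atoms: potassium hydroxide, [K+].[OH-]; iodomethane, CI
Why: Saponification by acyl–oxygen cleavage opens the γ-lactone and cleaves the isopropyl ester without touching C6, and SN2 methylation of the dicarboxylate without acidification should avoid relactonisation.

Step 7
Reactants: 11 6α,8α-dihydroxy dimethyl ester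
Product: 12 6,8-bis(triethylsilyl) ether
Conditions: Et3SiOTf, 2,6-lutidine, CH2Cl2, −78 to 0 °C
Reagents that add atoms: triethylsilyl trifluoromethanesulfonate, CC[Si](CC)(CC)OS(=O)(=O)C(F)(F)F
Why: Silyl triflate silylation is strong enough for the hindered secondary C6 and tertiary C8 alcohols and, being non-basic at oxygen, should not trigger lactonisation of the 6-hydroxy ester.

Step 8
Reactants: 12 6,8-bis(triethylsilyl) ether
Product: 13 C13 N-methoxy-N-methyl amide
Conditions: MeNH(OMe)·HCl, i-PrMgCl, THF, −20 °C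
Reagents that add atoms: N,O-dimethylhydroxylamine hydrochloride, CNOC.Cl
Why: Aminolysis by the chloromagnesium amide should occur only at the unhindered C13 methyl ester, because the C18 ester on the quaternary C4 is inert.

Step 9
Reactants: 13 C13 N-methoxy-N-methyl amide
Product: 14 C13 methyl ketone
Conditions: MeMgBr, THF, 0 °C
Reagents that add atoms: methylmagnesium bromide, C[Mg]Br
Why: Weinreb ketone synthesis, in which the chelated tetrahedral adduct prevents over-addition and the hindered C18 ester should not react at 0 °C.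

Step 10
Reactants: 14 C13 methyl ketone
Product: 16 C13 enol triflate, via lithium enolate 15 (not isolated)
Conditions: LiN(iPr)2, THF, −78 °C; N-(5-chloropyridin-2-yl)bis(trifluoromethanesulfonimide), −78 to 0 °C
Reagents that add atoms: N-(5-chloropyridin-2-yl)bis(trifluoromethanesulfonimide), FC(F)(F)S(=O)(=O)N(c1ccc(Cl)cn1)S(=O)(=O)C(F)(F)F
Why: Kinetic deprotonation at −78 °C takes place at the methyl group rather than at C12, and O-sulfonylation of the terminal enolate gives the 2-triflyloxy-1-alkene; the C18 ester has no α-hydrogen.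

Step 11
Reactants: 17 but-3-yn-1-ol
Product: 18 tert-butyl(but-3-yn-1-yloxy)dimethylsilane
Conditions: TBSCl, imidazole, DMF, rt
Reagents that add atoms: tert-butyldimethylsilyl chloride, CC(C)(C)[Si](C)(C)Cl
Why: Standard silylation of a primary alcohol, giving an ether that tolerates organoaluminium and organolithium reagents.

Step 12
Reactants: 18 tert-butyl(but-3-yn-1-yloxy)dimethylsilane
Product: 21 (E)-6-[(tert-butyldimethylsilyl)oxy]-4-methylhex-3-en-1-ol, via alkenyldimethylalane 19 (not isolated), via lithium alkenylalanate 20 (not isolated)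
Conditions: Me3Al, Cp2ZrCl2 (0.25 equiv), CH2Cl2, 0 °C to rt; evaporate; n-BuLi, THF–hexane, −78 °C; ethylene oxide, −78 to 0 °C
Reagents that add atoms: trimethylaluminium, C[Al](C)C; oxirane, C1CO1
Why: Zirconium-catalysed Negishi carboalumination adds CH3 and Al syn across the alkyne with methyl on the internal carbon, and the derived alanate opens ethylene oxide with retention of alkene geometry, which fixes the (E)-trisubstituted alkene (C2' cis to the methyl).

Step 13
Reactants: 21 (E)-6-[(tert-butyldimethylsilyl)oxy]-4-methylhex-3-en-1-ol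
Product: 22 (E)-6-[(tert-butyldimethylsilyl)oxy]-4-methylhex-3-enal
Conditions: Dess–Martin periodinane, NaHCO3, CH2Cl2, 0 °C; used at once
Reagents that add atoms: none
Why: Dess–Martin oxidation under buffered, non-basic conditions should give the β,γ-unsaturated aldehyde without migration of the double bond into conjugation.

Step 14
Reactants: 16 C13 enol triflate; 22 (E)-6-[(tert-butyldimethylsilyl)oxy]-4-methylhex-3-enal
Product: 23 allylic alcohol (both C1' epimers)
Conditions: CrCl2 (excess), NiCl2 (cat.), DMF, rt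
Reagents that add atoms: none
Why: Nozaki–Hiyama–Kishi coupling, in which zerovalent nickel (formed by divalent chromium) inserts into the enol triflate, transmetalation gives an alkenyl species of trivalent chromium, and this adds chemoselectively to the aldehyde in the presence of esters and silyl ethers; no control at C1' is needed because the alcohol is oxidised next.

Step 15
Reactants: 23 allylic alcohol (both C1' epimers)
Product: 24 α-methylene ketone (C1' ketone)
Conditions: Dess–Martin periodinane, NaHCO3, CH2Cl2, 0 °C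
Reagents that add atoms: none
Why: Dess–Martin oxidation converges both epimers to one enone, and the buffered, cold conditions should prevent isomerisation of the skipped C3'=C4' alkene.

Step 16
Reactants: 24 α-methylene ketone
Product: 25 (1'R)-allylic alcohol
Conditions: (S)-2-methyl-CBS-oxazaborolidine, catecholborane, toluene, −78 °C
Reagents that add atoms: none
Why: Corey–Bakshi–Shibata reduction, in which the ketone binds the oxazaborolidine with the branched 1-substituted vinyl group as the large substituent so that hydride delivery should give the (1'R) carbinol, and catecholborane at low temperature avoids hydroboration of the alkenes.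

Step 17
Reactants: 25 (1'R)-allylic alcohol
Product: 26 (1'S)-allylic chloride
Conditions: PPh3, hexachloroacetone, CH2Cl2, 0 °C
Reagents that add atoms: hexachloroacetone, ClC(Cl)(Cl)C(=O)C(Cl)(Cl)Cl
Why: Appel-type chlorination, in which chloride displaces the alkoxyphosphonium group by SN2 with inversion, under conditions known to keep allylic transposition of secondary allylic alcohols to a minimum.

Step 18
Reactants: 26 (1'S)-allylic chloride
Product: 27 (3'S,4'S)-epoxide
Conditions: L-fructose-derived Shi ketone (0.3 equiv), KHSO5 (Oxone), K2CO3, Bu4NHSO4, MeCN–CH2(OMe)2–aq. Na2B4O7 buffer, 0 °C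
Reagents that add atoms: potassium peroxymonosulfate, [K+].[O-]S(=O)(=O)OO
Why: Shi epoxidation, in which the chiral dioxirane should attack the electron-rich trisubstituted alkene in preference to the 1,1-disubstituted alkene deactivated by the allylic chlorine, and the spiro transition state of this catalyst enantiomer sets (3'S,4'S) under catalyst control.

Step 19
Reactants: 27 (3'S,4'S)-epoxide
Product: 28 (3'S)-hydroxy (4'R)-hydroperoxide
Conditions: H2O2 (anhydrous, in Et2O), H3PMo12O40 (cat.), Et2O, 0 °C to rt
Reagents that add atoms: hydrogen peroxide, OO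
Why: Acid-catalysed perhydrolysis of a trisubstituted epoxide, in which H2O2 should attack the tertiary C4' with inversion to place OOH and the C3' hydroxyl anti, which is the relationship needed for the trans ring fusion.

Step 20
Reactants: 28 (3'S)-hydroxy (4'R)-hydroperoxide
Product: 29 1,2-dioxane
Conditions: Cs2CO3, DMF, 0 °C
Reagents that add atoms: none
Why: Intramolecular SN2 alkylation of the hydroperoxide anion at the allylic C1' chloride (6-exo-tet) with inversion should give the (1'R) peroxide, because the transposed SN2' pathway would need an eight-membered ring and the weak base deprotonates only the hydroperoxide.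

Step 21
Reactants: 29 1,2-dioxane
Product: 30 tetraol
Conditions: HF·pyridine, pyridine, THF, 0 °C to rt
Reagents that add atoms: none
Why: Fluoride-driven cleavage of the three silyl ethers under buffered acidic conditions that dialkyl peroxides and the allylic peroxide tolerate.

Step 22
Reactants: 30 tetraol
Product: 33 target CNP0162504.1, via hydroxy aldehyde 31 (not isolated), via lactol 32 (not isolated)
Conditions: TEMPO (cat.), PhI(OAc)2, CH2Cl2, rt
Reagents that add atoms: none
Why: Oxoammonium oxidation takes the primary alcohol first, the γ-hydroxy aldehyde should close to the lactol through the trans-diequatorial C3' hydroxyl and be oxidised on to the trans-fused γ-lactone, while the hindered secondary C6 alcohol and the tertiary alcohol are expected to remain.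

**Compound list**
1 | abietic acid (abieta-7,13-dien-18-oic acid) | CC(C)C1=CC2=CC[C@H]3[C@](C)(C(=O)O)CCC[C@]3(C)[C@H]2CC1 | starting material
2 | 13α,14α-dihydroxyabiet-7-en-18-oic acid (cis-diol drawn for addition to the α face; both centres are lost on cleavage) | CC(C)[C@@]1(O)[C@H](O)C2=CC[C@H]3[C@](C)(C(=O)O)CCC[C@]3(C)[C@H]2CC1 | intermediate (not isolated)
3 | 13,14-seco keto enal acid: rings A and B of 1, C18 acid, C7=C8 alkene with CHO (C17) on C8, 4-methyl-3-oxopentyl chain on C9 | CC(C)C(=O)CC[C@@H]1[C@@]2(C)CCC[C@@](C)(C(=O)O)[C@@H]2CC=C1C=O | intermediate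
4 | C17 N-tosylhydrazone of 3 | CC(C)C(=O)CC[C@@H]1[C@@]2(C)CCC[C@@](C)(C(=O)O)[C@@H]2CC=C1/C=N/NS(=O)(=O)c1ccc(C)cc1 | intermediate (not isolated)
5 | allylic diazene (CH2–N=NH on C8 of the C7=C8 alkene) | CC(C)C(=O)CC[C@@H]1[C@@]2(C)CCC[C@@](C)(C(=O)O)[C@@H]2CC=C1CN=N | intermediate (not isolated)
6 | 8(17)-exocyclic alkene keto acid (C8=CH2, C13 isopropyl ketone, C18 acid) | CC(C)C(=O)CC[C@@H]1[C@@]2(C)CCC[C@@](C)(C(=O)O)[C@@H]2CCC1=C | intermediate
7 | 8α-hydroxy-8β-methyl 13-keto acid | CC(C)C(=O)CC[C@@H]1[C@@]2(C)CCC[C@@](C)(C(=O)O)[C@@H]2CC[C@@]1(C)O | intermediate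
8 | 8α-hydroxy 18-acid with isopropyl C13 ester (key-step precursor) | CC(C)OC(=O)CC[C@@H]1[C@@]2(C)CCC[C@@](C)(C(=O)O)[C@@H]2CC[C@@]1(C)O | intermediate
9 | 18,6α-lactone (γ-lactone C18–O–C6, 8α-OH, isopropyl C13 ester) | CC(C)OC(=O)CC[C@@H]1[C@@]2(C)CCC[C@@](C)(C(=O)O3)[C@@H]2[C@@H]3C[C@@]1(C)O | intermediate
10 | dipotassium 6α,8α-dihydroxy-13,18-dicarboxylate | [K+].[K+].[O-]C(=O)CC[C@@H]1[C@@]2(C)CCC[C@@](C)(C([O-])=O)[C@@H]2[C@@H](O)C[C@@]1(C)O | intermediate (not isolated)
11 | 6α,8α-dihydroxy dimethyl ester (C13 and C18 methyl esters) | COC(=O)CC[C@@H]1[C@@]2(C)CCC[C@@](C)(C(=O)OC)[C@@H]2[C@@H](O)C[C@@]1(C)O | intermediate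
12 | 6α,8α-bis(triethylsilyloxy) dimethyl ester | COC(=O)CC[C@@H]1[C@@]2(C)CCC[C@@](C)(C(=O)OC)[C@@H]2[C@@H](O[Si](CC)(CC)CC)C[C@@]1(C)O[Si](CC)(CC)CC | intermediate
13 | C13 N-methoxy-N-methyl amide, C18 methyl ester, bis-silyl ether | CON(C)C(=O)CC[C@@H]1[C@@]2(C)CCC[C@@](C)(C(=O)OC)[C@@H]2[C@@H](O[Si](CC)(CC)CC)C[C@@]1(C)O[Si](CC)(CC)CC | intermediate
14 | C13 methyl ketone, C18 methyl ester, bis-silyl ether | CC(=O)CC[C@@H]1[C@@]2(C)CCC[C@@](C)(C(=O)OC)[C@@H]2[C@@H](O[Si](CC)(CC)CC)C[C@@]1(C)O[Si](CC)(CC)CC | intermediate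
15 | terminal lithium enolate of 14 | C=C(O[Li])CC[C@@H]1[C@@]2(C)CCC[C@@](C)(C(=O)OC)[C@@H]2[C@@H](O[Si](CC)(CC)CC)C[C@@]1(C)O[Si](CC)(CC)CC | intermediate (not isolated)
16 | C13 enol triflate (2-triflyloxy-1-alkene) | C=C(OS(=O)(=O)C(F)(F)F)CC[C@@H]1[C@@]2(C)CCC[C@@](C)(C(=O)OC)[C@@H]2[C@@H](O[Si](CC)(CC)CC)C[C@@]1(C)O[Si](CC)(CC)CC | intermediate
17 | but-3-yn-1-ol | C#CCCO | starting material
18 | tert-butyl(but-3-yn-1-yloxy)dimethylsilane | C#CCCO[Si](C)(C)C(C)(C)C | intermediate
19 | (E)-alkenyldimethylalane (Al cis to the new methyl) | C[Al](C)/C=C(\C)CCO[Si](C)(C)C(C)(C)C | intermediate (not isolated)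
20 | lithium butyl(alkenyl)dimethylalanate | [Li+].CCCC[Al-](C)(C)/C=C(\C)CCO[Si](C)(C)C(C)(C)C | intermediate (not isolated)
21 | (E)-6-[(tert-butyldimethylsilyl)oxy]-4-methylhex-3-en-1-ol | OCC/C=C(\C)CCO[Si](C)(C)C(C)(C)C | intermediate
22 | (E)-6-[(tert-butyldimethylsilyl)oxy]-4-methylhex-3-enal | O=CC/C=C(\C)CCO[Si](C)(C)C(C)(C)C | intermediate
23 | coupled allylic alcohol, 13-methylene, C1'–OH as both epimers, (E)-C3'=C4' | C=C(CC[C@@H]1[C@@]2(C)CCC[C@@](C)(C(=O)OC)[C@@H]2[C@@H](O[Si](CC)(CC)CC)C[C@@]1(C)O[Si](CC)(CC)CC)C(O)C/C=C(\C)CCO[Si](C)(C)C(C)(C)C | intermediate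
24 | α-methylene ketone (C1' ketone) | C=C(CC[C@@H]1[C@@]2(C)CCC[C@@](C)(C(=O)OC)[C@@H]2[C@@H](O[Si](CC)(CC)CC)C[C@@]1(C)O[Si](CC)(CC)CC)C(=O)C/C=C(\C)CCO[Si](C)(C)C(C)(C)C | intermediate
25 | (1'R)-allylic alcohol | C=C(CC[C@@H]1[C@@]2(C)CCC[C@@](C)(C(=O)OC)[C@@H]2[C@@H](O[Si](CC)(CC)CC)C[C@@]1(C)O[Si](CC)(CC)CC)[C@H](O)C/C=C(\C)CCO[Si](C)(C)C(C)(C)C | intermediate
26 | (1'S)-allylic chloride | C=C(CC[C@@H]1[C@@]2(C)CCC[C@@](C)(C(=O)OC)[C@@H]2[C@@H](O[Si](CC)(CC)CC)C[C@@]1(C)O[Si](CC)(CC)CC)[C@@H](Cl)C/C=C(\C)CCO[Si](C)(C)C(C)(C)C | intermediate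
27 | (1'S)-chloride (3'S,4'S)-epoxide | C=C(CC[C@@H]1[C@@]2(C)CCC[C@@](C)(C(=O)OC)[C@@H]2[C@@H](O[Si](CC)(CC)CC)C[C@@]1(C)O[Si](CC)(CC)CC)[C@@H](Cl)C[C@@H]3O[C@@]3(C)CCO[Si](C)(C)C(C)(C)C | intermediate
28 | (1'S)-chloride (3'S)-alcohol (4'R)-hydroperoxide | C=C(CC[C@@H]1[C@@]2(C)CCC[C@@](C)(C(=O)OC)[C@@H]2[C@@H](O[Si](CC)(CC)CC)C[C@@]1(C)O[Si](CC)(CC)CC)[C@@H](Cl)C[C@H](O)[C@](C)(OO)CCO[Si](C)(C)C(C)(C)C | intermediate
29 | (1'R,3'S,4'R)-1,2-dioxane with 3'-OH, 4'-methyl and 4'-(2-silyloxyethyl) | C=C(CC[C@@H]1[C@@]2(C)CCC[C@@](C)(C(=O)OC)[C@@H]2[C@@H](O[Si](CC)(CC)CC)C[C@@]1(C)O[Si](CC)(CC)CC)[C@H]3C[C@H](O)[C@@](C)(CCO[Si](C)(C)C(C)(C)C)OO3 | intermediate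
30 | tetraol (6α-OH, 8α-OH, 3'-OH, primary 6'-OH) | C=C(CC[C@@H]1[C@@]2(C)CCC[C@@](C)(C(=O)OC)[C@@H]2[C@@H](O)C[C@@]1(C)O)[C@H]3C[C@H](O)[C@@](C)(CCO)OO3 | intermediate
31 | 3'-hydroxy 6'-aldehyde | C=C(CC[C@@H]1[C@@]2(C)CCC[C@@](C)(C(=O)OC)[C@@H]2[C@@H](O)C[C@@]1(C)O)[C@H]3C[C@H](O)[C@@](C)(CC=O)OO3 | intermediate (not isolated)
32 | trans-fused lactol | C=C(CC[C@@H]1[C@@]2(C)CCC[C@@](C)(C(=O)OC)[C@@H]2[C@@H](O)C[C@@]1(C)O)[C@H]3C[C@@H]4OC(O)C[C@@]4(C)OO3 | intermediate (not isolated)
33 | CNP0162504.1 | C=C(CC[C@@H]1[C@@]2(C)CCC[C@@](C)(C(=O)OC)[C@@H]2[C@@H](O)C[C@@]1(C)O)[C@H]1C[C@@H]2OC(=O)C[C@@]2(C)OO1 | target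

**Step count**
Total: 22 steps. Longest linear sequence: 19 steps (steps 1–10 and 14–22, from abietic acid); aldehyde 22 takes 3 steps from but-3-yn-1-ol.

**Steps most likely to fail, with fallbacks**

Step 5 (directed C–H lactonisation). The oxidant may attack other C–H bonds (the tertiary C5 and C9 positions), the catalyst may be consumed before the strained bridging hydrogen abstraction takes place, or over-oxidation may set in. The fallback replaces the metal-oxo step with an amidyl-radical 1,5-hydrogen transfer and sets out from 8. The tertiary alcohol is first masked with Ac2O and catalytic Me3SiOTf (aqueous work-up) to give the 8α-acetoxy acid F1, so that no alkoxy radical can form later. The acid is converted with (COCl)2 and then NH3 into the primary 18-carboxamide F2. Irradiation with PhI(OAc)2 and I2 gives the N-iodoamide F3 in the flask. Its amidyl radical abstracts the 6α-hydrogen, iodine transfer and closure through the amide oxygen give the iminolactone F4, and aqueous hydrolysis gives the 8α-acetoxy 18,6α-lactone F5. Under the conditions of step 6, F5 loses the acetate, the isopropyl ester and the lactone bridge together, and the route is rejoined at 11.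

Step 20 (peroxide ring closure). Displacement at the secondary allylic chloride may be slow, and elimination to a diene, ionisation with loss of configuration, or base-induced fragmentation of the secondary allylic peroxide may compete; the preceding chlorination may also leak through allylic transposition. The fallback reverses the order of the two C–O bond formations and sets out from 24. Reduction with the (R)-oxazaborolidine and catecholborane gives the (1'S)-allylic alcohol F6. Shi epoxidation with the same L-fructose-derived ketone gives the (1'S,3'S,4'S)-epoxy alcohol F7. Mesylation at −78 °C (MsCl, Et3N) gives the mesylate F8, which is not isolated and is displaced at once by anhydrous H2O2 with inversion to the (1'R)-hydroperoxy epoxide F9. Catalytic acid (camphorsulfonic acid, CH2Cl2, 0 °C) then opens the epoxide at the tertiary, cation-stabilising C4' with inversion (6-endo), which gives 29, where the route is rejoined.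

Step 3 (Mukaiyama hydration). Oxygen capture by the C8 radical may show poor facial selectivity, and the free acid may slow the cobalt cycle. The fallback uses polar chemistry and sets out from 6. Epoxidation with mCPBA (NaHCO3, CH2Cl2, 0 °C), expected on the α face away from the axial C10 methyl, gives the 8α,17-epoxide F10. LiI with AcOH in THF opens it at the primary carbon to the iodohydrin F11. Bu3SnH with AIBN removes the iodine to give 7, where the route is rejoined.

**Further compounds**
F1 | step 5 | 8α-acetoxy 18-acid with isopropyl C13 ester | CC(C)OC(=O)CC[C@@H]1[C@@]2(C)CCC[C@@](C)(C(=O)O)[C@@H]2CC[C@@]1(C)OC(C)=O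
F2 | step 5 | 8α-acetoxy 18-carboxamide | CC(C)OC(=O)CC[C@@H]1[C@@]2(C)CCC[C@@](C)(C(N)=O)[C@@H]2CC[C@@]1(C)OC(C)=O
F3 | step 5 | N-iodo 18-carboxamide | CC(C)OC(=O)CC[C@@H]1[C@@]2(C)CCC[C@@](C)(C(=O)NI)[C@@H]2CC[C@@]1(C)OC(C)=O
F4 | step 5 | 18,6α-iminolactone | CC(C)OC(=O)CC[C@@H]1[C@@]2(C)CCC[C@@](C)(C(=N)O3)[C@@H]2[C@@H]3C[C@@]1(C)OC(C)=O
F5 | step 5 | 8α-acetoxy 18,6α-lactone | CC(C)OC(=O)CC[C@@H]1[C@@]2(C)CCC[C@@](C)(C(=O)O3)[C@@H]2[C@@H]3C[C@@]1(C)OC(C)=O
F6 | step 20 | (1'S)-allylic alcohol | C=C(CC[C@@H]1[C@@]2(C)CCC[C@@](C)(C(=O)OC)[C@@H]2[C@@H](O[Si](CC)(CC)CC)C[C@@]1(C)O[Si](CC)(CC)CC)[C@@H](O)C/C=C(\C)CCO[Si](C)(C)C(C)(C)C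
F7 | step 20 | (1'S,3'S,4'S)-epoxy alcohol | C=C(CC[C@@H]1[C@@]2(C)CCC[C@@](C)(C(=O)OC)[C@@H]2[C@@H](O[Si](CC)(CC)CC)C[C@@]1(C)O[Si](CC)(CC)CC)[C@@H](O)C[C@@H]3O[C@@]3(C)CCO[Si](C)(C)C(C)(C)C
F8 | step 20 | (1'S)-mesylate of the epoxy alcohol | C=C(CC[C@@H]1[C@@]2(C)CCC[C@@](C)(C(=O)OC)[C@@H]2[C@@H](O[Si](CC)(CC)CC)C[C@@]1(C)O[Si](CC)(CC)CC)[C@@H](OS(C)(=O)=O)C[C@@H]3O[C@@]3(C)CCO[Si](C)(C)C(C)(C)C
F9 | step 20 | (1'R)-hydroperoxy (3'S,4'S)-epoxide | C=C(CC[C@@H]1[C@@]2(C)CCC[C@@](C)(C(=O)OC)[C@@H]2[C@@H](O[Si](CC)(CC)CC)C[C@@]1(C)O[Si](CC)(CC)CC)[C@H](OO)C[C@@H]3O[C@@]3(C)CCO[Si](C)(C)C(C)(C)C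
F10 | step 3 | 8α,17-epoxide keto acid | CC(C)C(=O)CC[C@@H]1[C@@]2(C)CCC[C@@](C)(C(=O)O)[C@@H]2CC[C@]13CO3
F11 | step 3 | 8α-hydroxy 17-iodide keto acid | CC(C)C(=O)CC[C@@H]1[C@@]2(C)CCC[C@@](C)(C(=O)O)[C@@H]2CC[C@@]1(CI)O
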